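**Retrosynthetic overview**
- Kazinol J comes from its tris-MOM ether by one global acetal cleavage.
- Key disconnection: the ring-B aryl–CH2 bond of the diarylpropane and the neighbouring aryl–prenyl bond are made together in one Pd/norbornene (Catellani-type) ortho-C–H alkylation/ipso-prenylation. The three partners are a 2-prenyl aryl iodide, a ring-A 3-arylpropyl iodide and prenyl-Bpin.
- Ring-B iodide: catechol → bis-MOM ether → para-bromination → metalation between OMOM and Br, Cu-mediated prenylation → Br-to-I exchange.
- Ring-A iodide: resorcinol + acrylic acid give a dihydrocoumarin, which fixes the chain position and differentiates the two oxygens; then MOM protection, LiAlH4 opening, phenol O-methylation and iodination.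
- Both benzene rings are bought intact (catechol, resorcinol). The only ring formed is the temporary lactone, which is reopened.

Assumption: the target has no stereocentres and no stereogenic alkenes (both prenyl alkenes carry two identical methyls), so the SMILES defines one achiral compound and no stereocontrol is needed.

**Ring-B fragment**

Step 1
Reactants: 1 catechol
Product: 2 1,2-bis(methoxymethoxy)benzene
Conditions: MOMCl (2.5 equiv), i-Pr2NEt (3 equiv), CH2Cl2, 0 °C → rt
Reagents that add atoms: chloromethyl methyl ether, COCCl
Why: Standard O-alkylation of both phenols (MOM acetal formation); MOM is base-stable and a strong ortho-directing group for step 3.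

Step 2
Reactants: 2 1,2-bis(methoxymethoxy)benzene
Product: 3 4-bromo-1,2-bis(methoxymethoxy)benzene
Conditions: NBS (1.0 equiv), MeCN, 0 °C → rt
Reagents that add atoms: N-bromosuccinimide, O=C1CCC(=O)N1Br
Why: Electrophilic aromatic bromination of a 1,2-dialkoxybenzene goes para to an alkoxy group, and one equivalent stops at the monobromide.

Step 3
Reactants: 3 4-bromo-1,2-bis(methoxymethoxy)benzene; 4 prenyl bromide (1-bromo-3-methylbut-2-ene)
Product: 5 1-bromo-3,4-bis(methoxymethoxy)-2-(3-methylbut-2-en-1-yl)benzene
Conditions: LDA (1.1 equiv), THF, −78 °C, 1 h; CuBr·SMe2 (1.1 equiv), −78 → −40 °C; then 4 (1.5 equiv), −40 → 0 °C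
Reagents that add atoms: none (the prenyl group comes from reactant 4)
Why: Directed ortho-metalation removes the most acidic proton, flanked by OMOM and Br; the aryllithium is stable at −78 °C, and after Li→Cu transmetalation the arylcopper alkylates prenyl bromide at the primary carbon (SN2) to give the linear prenyl arene.

Step 4
Reactants: 5 1-bromo-3,4-bis(methoxymethoxy)-2-(3-methylbut-2-en-1-yl)benzene
Product: 6 1-iodo-3,4-bis(methoxymethoxy)-2-(3-methylbut-2-en-1-yl)benzene
Conditions: t-BuLi (2.1 equiv), Et2O, −78 °C, 20 min; I2 (1.3 equiv) in THF, −78 °C → rt; aq. Na2S2O3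
Reagents that add atoms: iodine, II
Why: Br/Li exchange is faster than any deprotonation at −78 °C and iodinolysis of the aryllithium gives the aryl iodide, the preferred electrophile for Pd/norbornene catalysis.

**Ring-A fragment**

Step 5
Reactants: 7 resorcinol; 8 acrylic acid
Product: 9 7-hydroxychroman-2-one (7-hydroxy-3,4-dihydrocoumarin)
Conditions: Amberlyst-15, toluene, reflux, Dean–Stark
Reagents that add atoms: none
Why: Acid-catalysed Friedel–Crafts conjugate hydroarylation at C4 of resorcinol followed by lactonisation onto the ortho OH installs the three-carbon chain and leaves the para OH free, so the two oxygens are differentiated.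

Step 6
Reactants: 9 7-hydroxychroman-2-one
Product: 10 7-(methoxymethoxy)chroman-2-one
Conditions: MOMCl (1.3 equiv), i-Pr2NEt (2 equiv), CH2Cl2, 0 °C → rt
Reagents that add atoms: chloromethyl methyl ether, COCCl
Why: MOM etherification of the only free phenol under non-nucleophilic base leaves the aryl lactone intact.

Step 7
Reactants: 10 7-(methoxymethoxy)chroman-2-one
Product: 11 2-(3-hydroxypropyl)-5-(methoxymethoxy)phenol
Conditions: LiAlH4 (1.5 equiv), THF, 0 °C → rt; Rochelle salt workup
Reagents that add atoms: none
Why: Hydride reduction of the lactone opens it to the primary alcohol and releases the ortho phenol; the MOM acetal is inert to hydride and to the non-acidic workup.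

Step 8
Reactants: 11 2-(3-hydroxypropyl)-5-(methoxymethoxy)phenol
Product: 12 3-[2-methoxy-4-(methoxymethoxy)phenyl]propan-1-ol
Conditions: MeI (1.3 equiv), K2CO3 (2 equiv), acetone, reflux
Reagents that add atoms: iodomethane, CI
Why: Williamson methylation is chemoselective because K2CO3 deprotonates only the phenol (pKa about 10) and not the aliphatic alcohol.

Step 9
Reactants: 12 3-[2-methoxy-4-(methoxymethoxy)phenyl]propan-1-ol
Product: 13 1-(3-iodopropyl)-2-methoxy-4-(methoxymethoxy)benzene
Conditions: I2 (1.3 equiv), PPh3 (1.3 equiv), imidazole (2 equiv), CH2Cl2, 0 °C → rt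
Reagents that add atoms: iodine, II
Why: Appel-type (Garegg–Samuelsson) iodination converts the primary alcohol to the iodide under imidazole-buffered conditions that spare the MOM ether.

**Prenyl nucleophile**

Step 10
Reactants: 14 prenyl chloride (1-chloro-3-methylbut-2-ene)
Product: 15 prenylboronic acid pinacol ester (4,4,5,5-tetramethyl-2-(3-methylbut-2-en-1-yl)-1,3,2-dioxaborolane)
Conditions: B2pin2 (1.1 equiv), Pd2(dba)3 (1 mol %), THF, 60 °C
Reagents that add atoms: bis(pinacolato)diboron, CC1(C)OB(OC1(C)C)B1OC(C)(C)C(C)(C)O1
Why: Pd-catalysed allylic borylation (Miyaura-type) proceeds through a π-prenyl-Pd intermediate that takes boron at the less substituted terminus, giving the linear allylboronate.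

**Fragment union and endgame**

Step 11
Reactants: 6 1-iodo-3,4-bis(methoxymethoxy)-2-(3-methylbut-2-en-1-yl)benzene; 13 1-(3-iodopropyl)-2-methoxy-4-(methoxymethoxy)benzene; 15 prenylboronic acid pinacol ester
Product: 16 1-{3-[2-methoxy-4-(methoxymethoxy)phenyl]propyl}-4,5-bis(methoxymethoxy)-2,3-bis(3-methylbut-2-en-1-yl)benzene (tris-MOM Kazinol J)
Conditions: Pd(OAc)2 (10 mol %), P(2-furyl)3 (25 mol %), norbornene (2 equiv), Cs2CO3 (4 equiv), 13 (1.5 equiv), MeCN, 85 °C, Ar; 15 (2 equiv) with H2O (5 equiv) added by syringe pump over 4 h
Reagents that add atoms: none (norbornene is a transient mediator and is not incorporated)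
Why: Proposed new method: a Catellani-type ortho-C–H alkylation terminated by ipso-prenylation with an allylboronate. Pd(0) adds to the Ar–I bond of 6, norbornene inserts, and carbonate-assisted C–H palladation at the only free ortho position gives the aryl-norbornyl palladacycle; this adds the primary iodide 13 to give Pd(IV), which reductively eliminates the aryl–CH2 bond. Because both ortho positions are then substituted (prenyl and the new chain), norbornene is extruded by β-carbon elimination; the resulting 2,6-disubstituted aryl-Pd(II) transmetalates with prenyl-Bpin (carbonate/water activation, kept slow by syringe-pump addition so that it does not intercept the initial ArPdI), and the hindered aryl forces reductive elimination at the primary allyl terminus to give the linear prenyl. The closest known chemistry is Pd/norbornene ortho-alkylation with Heck or aryl-Suzuki termination, combined with linear-selective Suzuki coupling of prenylboronates; termination with an allyl/prenyl boronate has not been shown.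

Step 12
Reactants: 16 tris-MOM Kazinol J
Product: 17 Kazinol J
Conditions: 2 M aq. HCl/MeOH (1:5), degassed, 40 °C, 1–2 h, Ar; quench with NaHCO3 at full conversion
Reagents that add atoms: none
Why: Acid-catalysed acetal methanolysis removes all three aryl MOM ethers while the aryl methyl ether is untouched; mild temperature and short time limit chroman formation from the ortho-prenyl catechol.

**Compound list**
1 | catechol (benzene-1,2-diol) | Oc1ccccc1O | starting material
2 | 1,2-bis(methoxymethoxy)benzene | COCOc1ccccc1OCOC | intermediate
3 | 4-bromo-1,2-bis(methoxymethoxy)benzene | COCOc1ccc(Br)cc1OCOC | intermediate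
4 | prenyl bromide (1-bromo-3-methylbut-2-ene) | CC(C)=CCBr | starting material
5 | 1-bromo-3,4-bis(methoxymethoxy)-2-(3-methylbut-2-en-1-yl)benzene | COCOc1ccc(Br)c(CC=C(C)C)c1OCOC | intermediate
6 | 1-iodo-3,4-bis(methoxymethoxy)-2-(3-methylbut-2-en-1-yl)benzene | COCOc1ccc(I)c(CC=C(C)C)c1OCOC | intermediate
7 | resorcinol (benzene-1,3-diol) | Oc1cccc(O)c1 | starting material
8 | acrylic acid | C=CC(=O)O | starting material
9 | 7-hydroxychroman-2-one | O=C1CCc2ccc(O)cc2O1 | intermediate
10 | 7-(methoxymethoxy)chroman-2-one | COCOc1ccc2CCC(=O)Oc2c1 | intermediate
11 | 2-(3-hydroxypropyl)-5-(methoxymethoxy)phenol | COCOc1ccc(CCCO)c(O)c1 | intermediate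
12 | 3-[2-methoxy-4-(methoxymethoxy)phenyl]propan-1-ol | COCOc1ccc(CCCO)c(OC)c1 | intermediate
13 | 1-(3-iodopropyl)-2-methoxy-4-(methoxymethoxy)benzene | COCOc1ccc(CCCI)c(OC)c1 | intermediate
14 | prenyl chloride (1-chloro-3-methylbut-2-ene) | CC(C)=CCCl | starting material
15 | prenylboronic acid pinacol ester | CC(C)=CCB1OC(C)(C)C(C)(C)O1 | intermediate
16 | 1-{3-[2-methoxy-4-(methoxymethoxy)phenyl]propyl}-4,5-bis(methoxymethoxy)-2,3-bis(3-methylbut-2-en-1-yl)benzene | COCOc1ccc(CCCc2cc(OCOC)c(OCOC)c(CC=C(C)C)c2CC=C(C)C)c(OC)c1 | intermediate
17 | Kazinol J | COc1cc(O)ccc1CCCc1cc(O)c(O)c(CC=C(C)C)c1CC=C(C)C | target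

**Totals**
Total step count: 12.
Longest linear sequence: 7 steps (5, 6, 7, 8, 9, 11, 12, from resorcinol).

**Three steps most likely to fail**
1. Step 11 (proposed new three-component Pd/norbornene alkylation/prenylation).
 - Risks: direct Suzuki prenylation of 6 before norbornene insertion, branched (reverse-prenyl) or reduced ipso products, and norbornene-containing by-products.
 - Fallback (known chemistry only):
   - brominate 2 with 2 equiv NBS to the symmetric 4,5-dibromo-1,2-bis(methoxymethoxy)benzene and prenylate C3 as in step 3;
   - couple the less hindered C5–Br by B-alkyl Suzuki–Miyaura with the borinate from 13 (t-BuLi, B-MeO-9-BBN; PdCl2(dppf), K3PO4);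
   - install the second prenyl at the remaining C4–Br by Br/Li exchange, CuBr·SMe2 and prenyl bromide, giving the same compound 16.
2. Step 3 (metalation next to bromine, then prenylation).
 - Risks: aryne formation or halogen migration on warming, and SN2′ (reverse-prenyl) product.
 - Fallback: magnesiate with TMPMgCl·LiCl at 0 °C and trap with allyl bromide (no regiochemical ambiguity), then convert allyl to prenyl by cross-metathesis with 2-methyl-2-butene (Grubbs II) before step 4.
3. Step 12 (global MOM removal).
 - Risks: acid-induced cyclisation of the ortho-prenyl catechol to a 2,2-dimethylchroman, and air oxidation of the catechol.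
 - Fallback: change the protecting-group strategy to fluoride-labile SEM ethers (SEMCl in steps 1 and 6; OSEM directs the step 3 metalation equally well) and unmask with TBAF or CsF under non-acidic conditions.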